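**Plan**

- Retrosynthesis: the C12 silyl ether, the 5,6-epoxide and the C5=C6 bond (ring-closing metathesis) go first; the lactone is cut at O7–C19 and C8–C17 (lactate enolate aldol); the arms are cut at C8–C9 and C2–C3 (two acyl substitutions on a γ-lactone that relays between C2 and C9).
- Ring A (C1, C10–C14) is cut last, at C11–C12 and C1–C14 together. The methyl groups C15 and C20 are cis and 1,3 to each other across C10, so they can be tied through sulfur into a thian-4-one (C10 = ketone, C1 = β-keto ester carbon carrying C2). Its α and α′ carbons then match the 1,3-dioxygenated C12–C13–C14 unit, which is brought in as a β-silyl enal.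
- Forward: a Michael–aldol bicycloannulation builds ring A on the thiane template, C9 is added by homologation, Raney Ni cuts the template to the two methyl groups, the C2 and C9 arms are grown, the lactone is annulated and the ten-membered ring is closed last.
- Stereochemistry: C14 from the amine catalyst; C1, C11, C12 and C10 from the bicyclic template (C–Si to C–O with retention); C3 from sparteine; C2 from a hydroxyl-directed reduction; C9 and C8 from Felkin–Anh additions; C7 from allylic strain; C17 from (S)-lactic acid; C5/C6 from a hydroxyl-directed epoxidation.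

Key step: step 3

Remark: atoms are numbered as in the briarane skeleton of the target (C1 = quaternary ring-fusion carbon, C10 = its CH neighbour, C15 and C20 = methyl groups on C1 and C11). Hydroxy ketones 18 and 24 are drawn open-chain although they may rest as five-membered hemiketals. Intermediates are named descriptively; the SMILES in the compound list fix every stereocentre.

Step 1
Reactants: 1 prop-2-yn-1-ol
Product: 2 (E)-3-(dimethylphenylsilyl)prop-2-en-1-ol
Conditions: PhMe2SiH, PtCl2 (1 mol %), XPhos, THF, 50 °C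
Reagents that add atoms: dimethylphenylsilane C[SiH](C)c1ccccc1
Why: Platinum-catalysed syn-hydrosilylation of the propargylic alcohol should place silicon on the terminal carbon and give the (E)-β-silyl allylic alcohol.

Step 2
Reactants: 2 (E)-3-(dimethylphenylsilyl)prop-2-en-1-ol
Product: 3 (E)-3-(dimethylphenylsilyl)prop-2-enal
Conditions: MnO2, CH2Cl2, rt
Reagents that add atoms: none
Why: Allylic oxidation with MnO2 should stop at the enal and keep the (E) geometry.

Step 3
Reactants: 3 (E)-3-(dimethylphenylsilyl)prop-2-enal; 4 methyl 4-oxothiane-3-carboxylate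
Product: 6 methyl 8-(dimethylphenylsilyl)-6-hydroxy-9-oxo-3-thiabicyclo[3.3.1]nonane-1-carboxylate (bicyclic ketol; silyl axial and hydroxyl equatorial on ring A), via keto aldehyde Michael adduct 5 (not isolated)
Conditions: (R)-α,α-diphenylprolinol trimethylsilyl ether (10 mol %), PhCO2H (10 mol %), toluene, 0 °C to rt; then DBU (0.3 equiv), rt
Reagents that add atoms: none
Why: The secondary amine condenses with 3 to an (E)-iminium ion whose β-carbon (C14) is attacked by the enol of β-keto ester 4 through C1, and after hydrolysis DBU enolises the ketone of 5 towards its only free α′-carbon (C11), which adds to the aldehyde (C12) in an intramolecular aldol reaction. The closest known reaction type is the amine- or base-mediated Michael–aldol α,α′-annulation of cyclic β-keto esters with enals to bicyclo[3.3.1]nonan-9-ones. Ring A closes in a 6-(enolexo)-exo-trig aldol mode across the thianone, whose C15–S–C20 bridge can only be spanned diaxially. C14 is set by the catalyst (attack anti to the diphenyl(silyloxy)methyl group), C1 by a synclinal Michael transition state that keeps the silyl group anti to the thiane CH2 (silyl axial on ring A), C11 by the bridge geometry that forces both new bonds cis, and C12 by thermodynamic control, because the reversible aldol places the hydroxyl equatorial and away from the syn-axial silyl group. The step needs C-alkylation at the doubly activated carbon and no dehydration, which the acidity of the β-keto ester and the bridgehead position of C11 (Bredt's rule) should secure.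

Step 4
Reactants: 6 bicyclic ketol
Product: 7 tert-butyldimethylsilyl ether of 6 (silyl ether on the C12 oxygen)
Conditions: TBSOTf, 2,6-lutidine, CH2Cl2, −78 to 0 °C
Reagents that add atoms: tert-butyldimethylsilyl trifluoromethanesulfonate CC(C)(C)[Si](C)(C)OS(=O)(=O)C(F)(F)F
Why: Silyl triflate silylation under non-basic conditions should protect the aldol hydroxyl without retro-aldol cleavage; this group stays until the last step.

Step 5
Reactants: 7 silyl-protected bicyclic ketone
Product: 8 methyl 9-(methoxymethylidene)-3-thiabicyclo[3.3.1]nonane-1-carboxylate derivative (enol ether at C10; E/Z mixture)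
Conditions: Ph3P(CH2OMe)Cl, KN(SiMe3)2, THF, 0 °C to rt
Reagents that add atoms: (methoxymethyl)triphenylphosphonium chloride COC[P+](c1ccccc1)(c1ccccc1)c1ccccc1.[Cl-]
Why: Wittig methoxymethylenation of the bridging ketone, which cannot enolise at either bridgehead, should install C9 as an enol ether.

Step 6
Reactants: 8 enol ether
Product: 10 bicyclic aldehyde with the formyl group (C9) on C10 equatorial on ring A, via C10-epimeric aldehyde mixture 9 (not isolated)
Conditions: TsOH·H2O (cat.), acetone–H2O, 40 °C; then DBU (0.2 equiv), CH2Cl2, rt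
Reagents that add atoms: water O
Why: Acid hydrolysis of the enol ether gives the aldehyde, and base-mediated epimerisation through its enol should place the formyl group away from the syn-axial silyl group of ring A, which is the C10 configuration of the target (thermodynamic control).

Step 7
Reactants: 10 bicyclic aldehyde
Product: 12 thia-bridged γ-lactone (C2 carbonyl; ring oxygen on C9), via hydroxy ester 11 (not isolated)
Conditions: NaBH4, MeOH, 0 °C to rt
Reagents that add atoms: none
Why: Borohydride reduction of the aldehyde gives an alkoxide that acylates on the neighbouring bridgehead ester (lactonisation), so O9 and the C2 carbonyl are differentiated without protecting groups.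

Step 8
Reactants: 12 thia-bridged γ-lactone
Product: 13 trans-fused cyclohexane γ-lactone with cis methyl groups C15 and C20 (C14 silyl; C12 silyl ether)
Conditions: Raney Ni, EtOH, rt
Reagents that add atoms: none
Why: Raney Ni hydrogenolysis of both C–S bonds (desulfurisation of the thiane template) should uncover the two cis methyl groups; lactone, silyl ether and arylsilane are inert.

Step 9
Reactants: 13 silyl lactone
Product: 14 hydroxy lactone (axial C14 hydroxyl)
Conditions: KBr, AcOOH, NaOAc, AcOH, rt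
Reagents that add atoms: peracetic acid CC(=O)OO
Why: Fleming–Tamao oxidation (ipso-bromodesilylation of the phenyl group, then peracid-induced 1,2-shift from silicon to oxygen) should convert C–Si into C–OH with retention.

Step 10
Reactants: 15 3-methylbut-3-en-1-ol
Product: 16 3-methylbut-3-enyl N,N-diisopropylcarbamate
Conditions: NaH, THF, 0 °C; then iPr2NCOCl, reflux
Reagents that add atoms: N,N-diisopropylcarbamoyl chloride CC(C)N(C(C)C)C(=O)Cl
Why: O-Carbamoylation of the alkoxide gives the carbamate needed for directed α-lithiation.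

Step 11
Reactants: 16 3-methylbut-3-enyl N,N-diisopropylcarbamate; 14 hydroxy lactone
Product: 18 α-carbamoyloxy ketone (C2 ketone; C3 carbamate; free C9 and C14 hydroxyls), via lithiated carbamate 17 (not isolated)
Conditions: 16 (2.5 equiv), s-BuLi, (+)-sparteine, Et2O, −78 °C; then 14, −78 to −40 °C; aq. NH4Cl
Reagents that add atoms: none
Why: Sparteine-mediated enantioselective α-deprotonation of the O-alkyl carbamate gives a configurationally stable carbanion that is acylated by the lactone with retention, so C3 is set by the diamine; the lithium hemiketal should prevent a second addition.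

Step 12
Reactants: 18 α-carbamoyloxy ketone
Product: 19 C2 carbinol (1,3-anti to the C14 hydroxyl; 2R)
Conditions: Me4NBH(OAc)3, MeCN–AcOH, −30 °C
Reagents that add atoms: none
Why: Evans–Saksena reduction: the C14 hydroxyl binds the triacetoxyborohydride and delivers hydride to C2 through a chair transition state with the carbonyl oxygen axial, which should give the 1,3-anti diol.

Step 13
Reactants: 19 C2 carbinol
Product: 21 second γ-lactone (C9 carbonyl; ring oxygen on C2), via lactol 20 (not isolated)
Conditions: TEMPO (0.2 equiv), PhI(OAc)2 (2.5 equiv), CH2Cl2, rt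
Reagents that add atoms: none
Why: Oxoammonium oxidation is selective for the primary C9 alcohol; the aldehyde is trapped by the C2 hydroxyl as a five-membered lactol and oxidised on to the lactone, which masks O2 and turns C9 into an acyl group.

Step 14
Reactants: 22 (E)-1-methoxybuta-1,3-diene; 21 second γ-lactone
Product: 24 dienyl ketone (C9 ketone bearing the 1-methoxybuta-1,3-dienyl group C8–C6), via 1-lithio-1-methoxybuta-1,3-diene 23 (not isolated)
Conditions: 22 (3 equiv), s-BuLi, THF, −78 °C; then 21, −78 °C; aq. NH4Cl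
Reagents that add atoms: none
Why: α-Lithiation of the dienol ether gives an acyl-anion equivalent that opens the lactone by acyl substitution; the lithium hemiketal stops at the ketone stage and the enol ether geometry (C9 cis to the vinyl group) is retained.

Step 15
Reactants: 24 dienyl ketone
Product: 25 C9 carbinol (9S)
Conditions: NaBH4, CeCl3·7H2O, MeOH, −78 °C
Reagents that add atoms: none
Why: Luche 1,2-reduction of the α-alkoxy dienone should follow the Felkin–Anh model (hydride anti to the quaternary C1 branch on C10), which gives the C9 configuration of the target.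

Step 16
Reactants: 25 C9 carbinol
Product: 26 tetraol (free hydroxyls on C2, C3, C9 and C14)
Conditions: LiAlH4, THF, reflux
Reagents that add atoms: none
Why: Hydride reduction is the standard cleavage of the N,N-diisopropylcarbamate and is used here while the molecule holds no ester.

Step 17
Reactants: 26 tetraol
Product: 27 tetrakis(triethylsilyl) ether
Conditions: TESOTf, 2,6-lutidine, CH2Cl2, −78 to 0 °C
Reagents that add atoms: triethylsilyl trifluoromethanesulfonate CC[Si](CC)(CC)OS(=O)(=O)C(F)(F)F
Why: Silyl triflate silylation protects the four secondary hydroxyls as acid-labile ethers that can later be removed beside the tert-butyldimethylsilyl ether at C12.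

Step 18
Reactants: 27 tetrakis(triethylsilyl) ether
Product: 29 acyloin (C7 hydroxyl; C8 ketone; 7S), via methoxy epoxide 28 (not isolated)
Conditions: dimethyldioxirane (1 equiv), acetone–CH2Cl2, −78 °C; then moist silica gel
Reagents that add atoms: dimethyldioxirane CC1(C)OO1; water O
Why: Rubottom-type oxidation: the dioxirane should epoxidise the most electron-rich enol ether double bond from the face opposite the C10 branch in the conformer that minimises allylic strain (C9–H eclipsing the alkene), and hydrolysis of the methoxy epoxide gives the acyloin.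

Step 19
Reactants: 29 acyloin
Product: 30 trimethylsilyl ether of the acyloin (keto diene)
Conditions: TMSCl, imidazole, DMF, 0 °C
Reagents that add atoms: chlorotrimethylsilane C[Si](C)(C)Cl
Why: A labile trimethylsilyl group on O7 suppresses chelation in the next step and can be released selectively afterwards.

Step 20
Reactants: 31 (S)-lactic acid
Product: 32 (2S,5S)-2-tert-butyl-5-methyl-1,3-dioxolan-4-one
Conditions: t-BuCHO, TsOH (cat.), H2SO4 (cat.), pentane, reflux with water separation; crystallisation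
Reagents that add atoms: pivalaldehyde CC(C)(C)C=O
Why: Acid-catalysed acetalisation gives the cis-dioxolanone, which stores the lactate stereocentre in the acetal carbon (self-regeneration of stereocentres).

Step 21
Reactants: 32 (2S,5S)-2-tert-butyl-5-methyl-1,3-dioxolan-4-one; 30 keto diene
Product: 34 aldol adduct (tertiary C8 alcohol bearing the dioxolanone at C17), via lithium enolate 33 (not isolated)
Conditions: 32, LiN(iPr)2, THF, −78 °C; then 30, −78 to −40 °C; aq. NH4Cl
Reagents that add atoms: none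
Why: The dioxolanone enolate reacts on the face anti to the tert-butyl group (sets C17, net retention of the lactate centre), and the ketone should be attacked in the Felkin–Anh sense with the C7 silyloxy group antiperiplanar (sets C8); aldol addition of this enolate to ketones is precedented.

Step 22
Reactants: 34 aldol adduct
Product: 35 γ-lactone (O7–C19) with free C8 and C17 hydroxyls and four triethylsilyl ethers
Conditions: K2CO3, MeOH, 0 °C
Reagents that add atoms: none
Why: Methanolysis of the trimethylsilyl ether frees the C7 alkoxide, which opens the dioxolanone by intramolecular acyl transfer (lactonisation) with loss of pivalaldehyde; O9 stays silylated, so only the O7 lactone can form.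

Step 23
Reactants: 35 silyl-protected lactone
Product: 36 hexol (secondary hydroxyls on C2, C3, C9, C14; tertiary on C8, C17)
Conditions: PPTS, MeOH, rt
Reagents that add atoms: none
Why: Mild acid-catalysed methanolysis should remove the triethylsilyl ethers selectively beside the secondary tert-butyldimethylsilyl ether.

Step 24
Reactants: 36 hexol
Product: 37 tetraacetate (acetates on O2, O3, O9, O14)
Conditions: Ac2O, pyridine, DMAP (cat.), CH2Cl2, rt
Reagents that add atoms: acetic anhydride CC(=O)OC(C)=O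
Why: DMAP-catalysed acetylation esterifies the four secondary alcohols, whereas the tertiary C8 and C17 hydroxyls should be too hindered to react.

Step 25
Reactants: 37 tetraacetate diene
Product: 38 ten-membered (Z)-cycloalkene (C5=C6)
Conditions: RuCl2(=CHPh)(PCy3)(H2IMes) (second-generation Grubbs catalyst, 20 mol %), toluene (1 mM), 80 °C
Reagents that add atoms: none
Why: Ring-closing metathesis between the vinyl group on C7 and the 1,1-disubstituted alkene at C5 closes the ten-membered ring; the trisubstituted alkene can only be (Z) in a ring of this size.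

Step 26
Reactants: 38 cycloalkene
Product: 39 5,6-epoxide (C12 silyl ether)
Conditions: mCPBA, NaHCO3, CH2Cl2, 0 °C
Reagents that add atoms: 3-chloroperbenzoic acid OOC(=O)c1cccc(Cl)c1
Why: Peracid epoxidation of the only alkene should be delivered by hydrogen bonding to the homoallylic C8 hydroxyl and occur anti to the allylic lactone oxygen, which gives the epoxide on the face of the C8 hydroxyl.

Step 27
Reactants: 39 epoxide silyl ether
Product: 40 CNP0287149.1 (target)
Conditions: HF·pyridine, pyridine, THF, 0 °C to rt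
Reagents that add atoms: none
Why: Buffered fluoride should cleave the remaining silyl ether at C12 without opening the epoxide or moving the acetates.

**Compound list**

1 | prop-2-yn-1-ol | C#CCO | starting material
2 | (E)-3-(dimethylphenylsilyl)prop-2-en-1-ol | OC/C=C/[Si](C)(C)c1ccccc1 | intermediate
3 | (E)-3-(dimethylphenylsilyl)prop-2-enal | O=C/C=C/[Si](C)(C)c1ccccc1 | intermediate
4 | methyl 4-oxothiane-3-carboxylate | COC(=O)C1CSCCC1=O | starting material
5 | methyl 3-[1-(dimethylphenylsilyl)-3-oxopropyl]-4-oxothiane-3-carboxylate (Michael adduct) | O=CC[C@H]([Si](C)(C)c1ccccc1)[C@]2(CSCCC2=O)C(=O)OC | intermediate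
6 | methyl 8-(dimethylphenylsilyl)-6-hydroxy-9-oxo-3-thiabicyclo[3.3.1]nonane-1-carboxylate | O=C2[C@@H](CS3)[C@@H](O)C[C@H]([Si](C)(C)c4ccccc4)[C@]2(C3)C(=O)OC | intermediate
7 | 6-O-tert-butyldimethylsilyl ether of 6 | O=C2[C@@H](CS3)[C@@H](O[Si](C)(C)C(C)(C)C)C[C@H]([Si](C)(C)c4ccccc4)[C@]2(C3)C(=O)OC | intermediate
8 | 9-(methoxymethylidene) enol ether of 7 (E/Z mixture) | COC=C2[C@@H](CS3)[C@@H](O[Si](C)(C)C(C)(C)C)C[C@H]([Si](C)(C)c4ccccc4)[C@]2(C3)C(=O)OC | intermediate
9 | 9-formyl compound, mixture of C10 epimers | O=CC2[C@@H](CS3)[C@@H](O[Si](C)(C)C(C)(C)C)C[C@H]([Si](C)(C)c4ccccc4)[C@]2(C3)C(=O)OC | intermediate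
10 | 9-formyl compound, formyl group equatorial on ring A | O=C[C@H]2[C@@H](CS3)[C@@H](O[Si](C)(C)C(C)(C)C)C[C@H]([Si](C)(C)c4ccccc4)[C@]2(C3)C(=O)OC | intermediate
11 | 9-(hydroxymethyl) ester | OC[C@H]2[C@@H](CS3)[C@@H](O[Si](C)(C)C(C)(C)C)C[C@H]([Si](C)(C)c4ccccc4)[C@]2(C3)C(=O)OC | intermediate
12 | thia-bridged γ-lactone (C2 carbonyl, ring oxygen on C9) | C1[C@H]2[C@@H](CS3)[C@@H](O[Si](C)(C)C(C)(C)C)C[C@H]([Si](C)(C)c4ccccc4)[C@]2(C3)C(=O)O1 | intermediate
13 | desulfurised γ-lactone with C15 and C20 methyl groups, C14 silyl | C1[C@H]2[C@@H](C)[C@@H](O[Si](C)(C)C(C)(C)C)C[C@H]([Si](C)(C)c3ccccc3)[C@]2(C)C(=O)O1 | intermediate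
14 | C14 hydroxy γ-lactone | C1[C@H]2[C@@H](C)[C@@H](O[Si](C)(C)C(C)(C)C)C[C@H](O)[C@]2(C)C(=O)O1 | intermediate
15 | 3-methylbut-3-en-1-ol | CC(=C)CCO | starting material
16 | 3-methylbut-3-enyl N,N-diisopropylcarbamate | CC(=C)CCOC(=O)N(C(C)C)C(C)C | intermediate
17 | (R)-1-lithio-3-methylbut-3-enyl N,N-diisopropylcarbamate, (+)-sparteine complex | [Li][C@H](CC(C)=C)OC(=O)N(C(C)C)C(C)C | intermediate
18 | C2 ketone with (3S) carbamate, free C9 and C14 hydroxyls | OC[C@H]2[C@@H](C)[C@@H](O[Si](C)(C)C(C)(C)C)C[C@H](O)[C@]2(C)C(=O)[C@H](CC(C)=C)OC(=O)N(C(C)C)C(C)C | intermediate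
19 | (2R) carbinol of 18 | OC[C@H]2[C@@H](C)[C@@H](O[Si](C)(C)C(C)(C)C)C[C@H](O)[C@]2(C)[C@@H](O)[C@H](CC(C)=C)OC(=O)N(C(C)C)C(C)C | intermediate
20 | lactol between C9 and O2 | OC1[C@H]2[C@@H](C)[C@@H](O[Si](C)(C)C(C)(C)C)C[C@H](O)[C@]2(C)[C@@H](O1)[C@H](CC(C)=C)OC(=O)N(C(C)C)C(C)C | intermediate
21 | second γ-lactone (C9 carbonyl, ring oxygen on C2) | O=C1[C@H]2[C@@H](C)[C@@H](O[Si](C)(C)C(C)(C)C)C[C@H](O)[C@]2(C)[C@@H](O1)[C@H](CC(C)=C)OC(=O)N(C(C)C)C(C)C | intermediate
22 | (E)-1-methoxybuta-1,3-diene | CO/C=C/C=C | starting material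
23 | 1-lithio-1-methoxybuta-1,3-diene (lithium cis to the vinyl group) | [Li]/C(OC)=C\C=C | intermediate
24 | C9 ketone bearing the 1-methoxybuta-1,3-dienyl group | C=C/C=C(OC)\C(=O)[C@H]2[C@@H](C)[C@@H](O[Si](C)(C)C(C)(C)C)C[C@H](O)[C@]2(C)[C@@H](O)[C@H](CC(C)=C)OC(=O)N(C(C)C)C(C)C | intermediate
25 | (9S) carbinol of 24 | C=C/C=C(OC)\[C@@H](O)[C@H]2[C@@H](C)[C@@H](O[Si](C)(C)C(C)(C)C)C[C@H](O)[C@]2(C)[C@@H](O)[C@H](CC(C)=C)OC(=O)N(C(C)C)C(C)C | intermediate
26 | tetraol (C2, C3, C9, C14) | C=C/C=C(OC)\[C@@H](O)[C@H]2[C@@H](C)[C@@H](O[Si](C)(C)C(C)(C)C)C[C@H](O)[C@]2(C)[C@@H](O)[C@H](CC(C)=C)O | intermediate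
27 | tetrakis(triethylsilyl) ether of 26 | C=C/C=C(OC)\[C@@H](O[Si](CC)(CC)CC)[C@H]2[C@@H](C)[C@@H](O[Si](C)(C)C(C)(C)C)C[C@H](O[Si](CC)(CC)CC)[C@]2(C)[C@@H](O[Si](CC)(CC)CC)[C@H](CC(C)=C)O[Si](CC)(CC)CC | intermediate
28 | 7,8-epoxy-8-methoxy compound | C=C[C@@H]1OC1(OC)[C@@H](O[Si](CC)(CC)CC)[C@H]2[C@@H](C)[C@@H](O[Si](C)(C)C(C)(C)C)C[C@H](O[Si](CC)(CC)CC)[C@]2(C)[C@@H](O[Si](CC)(CC)CC)[C@H](CC(C)=C)O[Si](CC)(CC)CC | intermediate
29 | acyloin (C7 hydroxyl, C8 ketone) | C=C[C@H](O)C(=O)[C@@H](O[Si](CC)(CC)CC)[C@H]2[C@@H](C)[C@@H](O[Si](C)(C)C(C)(C)C)C[C@H](O[Si](CC)(CC)CC)[C@]2(C)[C@@H](O[Si](CC)(CC)CC)[C@H](CC(C)=C)O[Si](CC)(CC)CC | intermediate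
30 | 7-O-trimethylsilyl ether of 29 (keto diene) | C=C[C@H](O[Si](C)(C)C)C(=O)[C@@H](O[Si](CC)(CC)CC)[C@H]2[C@@H](C)[C@@H](O[Si](C)(C)C(C)(C)C)C[C@H](O[Si](CC)(CC)CC)[C@]2(C)[C@@H](O[Si](CC)(CC)CC)[C@H](CC(C)=C)O[Si](CC)(CC)CC | intermediate
31 | (S)-lactic acid | C[C@H](O)C(=O)O | starting material
32 | (2S,5S)-2-tert-butyl-5-methyl-1,3-dioxolan-4-one | C[C@@H]1O[C@H](C(C)(C)C)OC1=O | intermediate
33 | lithium enolate of 32 | CC1=C(O[Li])O[C@@H](C(C)(C)C)O1 | intermediate
34 | aldol adduct (C8 tertiary alcohol, dioxolanone at C17) | C=C[C@H](O[Si](C)(C)C)[C@](O)([C@@]3(C)O[C@H](C(C)(C)C)OC3=O)[C@@H](O[Si](CC)(CC)CC)[C@H]2[C@@H](C)[C@@H](O[Si](C)(C)C(C)(C)C)C[C@H](O[Si](CC)(CC)CC)[C@]2(C)[C@@H](O[Si](CC)(CC)CC)[C@H](CC(C)=C)O[Si](CC)(CC)CC | intermediate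
35 | 8,17-dihydroxy γ-lactone, four triethylsilyl ethers | C=C[C@@H]3OC(=O)[C@](C)(O)[C@]3(O)[C@@H](O[Si](CC)(CC)CC)[C@H]2[C@@H](C)[C@@H](O[Si](C)(C)C(C)(C)C)C[C@H](O[Si](CC)(CC)CC)[C@]2(C)[C@@H](O[Si](CC)(CC)CC)[C@H](CC(C)=C)O[Si](CC)(CC)CC | intermediate
36 | hexol lactone (C12 silyl ether) | C=C[C@@H]3OC(=O)[C@](C)(O)[C@]3(O)[C@@H](O)[C@H]2[C@@H](C)[C@@H](O[Si](C)(C)C(C)(C)C)C[C@H](O)[C@]2(C)[C@@H](O)[C@H](CC(C)=C)O | intermediate
37 | 2,3,9,14-tetraacetate diene | C=C[C@@H]3OC(=O)[C@](C)(O)[C@]3(O)[C@@H](OC(C)=O)[C@H]2[C@@H](C)[C@@H](O[Si](C)(C)C(C)(C)C)C[C@H](OC(C)=O)[C@]2(C)[C@@H](OC(C)=O)[C@H](CC(C)=C)OC(C)=O | intermediate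
38 | (5Z)-briar-5-ene tetraacetate lactone, 12-O-silyl | CC(=O)O[C@H]1C/C(C)=C\[C@@H]2OC(=O)[C@](C)(O)[C@]2(O)[C@@H](OC(C)=O)[C@H]2[C@@H](C)[C@@H](O[Si](C)(C)C(C)(C)C)C[C@H](OC(C)=O)[C@]2(C)[C@H]1OC(C)=O | intermediate
39 | 12-O-tert-butyldimethylsilyl ether of the target | CC(=O)O[C@H]1C[C@@]2(C)O[C@H]2[C@@H]2OC(=O)[C@](C)(O)[C@]2(O)[C@@H](OC(C)=O)[C@H]2[C@@H](C)[C@@H](O[Si](C)(C)C(C)(C)C)C[C@H](OC(C)=O)[C@]2(C)[C@H]1OC(C)=O | intermediate
40 | CNP0287149.1 | CC(=O)O[C@H]1C[C@@]2(C)O[C@H]2[C@@H]2OC(=O)[C@](C)(O)[C@]2(O)[C@@H](OC(C)=O)[C@H]2[C@@H](C)[C@@H](O)C[C@H](OC(C)=O)[C@]2(C)[C@H]1OC(C)=O | target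

**Step count and risks**

Total step count: 27. Longest linear sequence: 25 steps (steps 1–9, 11–19 and 21–27).

Steps most likely to fail:

Step 21. The basic enolate may enolise the ketone at C7 or C9 instead of adding, may not reach the hindered carbonyl, or may attack the wrong face. Fallback, from 30 back to 35: 30 is treated with LiC≡COEt (THF, −78 °C), a small linear nucleophile, to give the ethoxyalkynyl carbinol F2. Removal of the trimethylsilyl group (K2CO3, MeOH) and heating (toluene, 110 °C) convert the ethoxyalkyne by retro-ene loss of ethene into a ketene, which the C7 hydroxyl traps as the β-hydroxy γ-lactone F3. Enolate formation with LiN(iPr)2 and oxidation with 2-(phenylsulfonyl)-3-phenyloxaziridine give the α-hydroxy lactone F4, and Dess–Martin oxidation gives the α-keto lactone F5. MeMgBr (THF, −78 °C) should then add to the ketone on the convex face anti to C9 and give 35.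

Step 11. The lithiated carbamate may be protonated or fail to add to the α-quaternary lactone carbonyl. Fallback, from 14 back to 19: 14 is reduced with (i-Bu)2AlH (toluene, −78 °C) to the ring-A lactol F1. F1 is treated with 17 after transmetalation with MgBr2·OEt2; the magnesium alkoxide of the C14 hydroxyl chelates the aldehyde (Cram–Reetz 1,3-anti control), so addition should give 19 directly and steps 11 and 12 are replaced.

Step 25. The lactone and four acetates may hold the two alkenes apart, so that oligomers form instead of the ring. Fallback, from 30 back to 38: the ring is closed before the lactone is annulated, while C8 is still trigonal and no fused ring strains the chain. Keto diene 30 is treated with the same ruthenium carbene (toluene, 80 °C, high dilution) to give the cyclodecenone F6. Addition of 33 gives the ring aldol adduct F7, K2CO3/MeOH gives the silyl-protected briarane lactone F8, PPTS/MeOH gives the briarane hexol F9, and acetylation (Ac2O, pyridine, DMAP) gives 38.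

Further compounds
F1 | step 11 | ring-A lactol (hemiacetal at C2, ring oxygen on C9) | C1[C@H]2[C@@H](C)[C@@H](O[Si](C)(C)C(C)(C)C)C[C@H](O)[C@]2(C)C(O)O1
F2 | step 21 | ethoxyalkynyl carbinol at C8 | C=C[C@H](O[Si](C)(C)C)[C@](O)(C#COCC)[C@@H](O[Si](CC)(CC)CC)[C@H]2[C@@H](C)[C@@H](O[Si](C)(C)C(C)(C)C)C[C@H](O[Si](CC)(CC)CC)[C@]2(C)[C@@H](O[Si](CC)(CC)CC)[C@H](CC(C)=C)O[Si](CC)(CC)CC
F3 | step 21 | β-hydroxy γ-lactone with C17 methylene | C=C[C@@H]3OC(=O)C[C@]3(O)[C@@H](O[Si](CC)(CC)CC)[C@H]2[C@@H](C)[C@@H](O[Si](C)(C)C(C)(C)C)C[C@H](O[Si](CC)(CC)CC)[C@]2(C)[C@@H](O[Si](CC)(CC)CC)[C@H](CC(C)=C)O[Si](CC)(CC)CC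
F4 | step 21 | α-hydroxy lactone (C17 epimers) | C=C[C@@H]3OC(=O)C(O)[C@]3(O)[C@@H](O[Si](CC)(CC)CC)[C@H]2[C@@H](C)[C@@H](O[Si](C)(C)C(C)(C)C)C[C@H](O[Si](CC)(CC)CC)[C@]2(C)[C@@H](O[Si](CC)(CC)CC)[C@H](CC(C)=C)O[Si](CC)(CC)CC
F5 | step 21 | α-keto lactone | C=C[C@@H]3OC(=O)C(=O)[C@]3(O)[C@@H](O[Si](CC)(CC)CC)[C@H]2[C@@H](C)[C@@H](O[Si](C)(C)C(C)(C)C)C[C@H](O[Si](CC)(CC)CC)[C@]2(C)[C@@H](O[Si](CC)(CC)CC)[C@H](CC(C)=C)O[Si](CC)(CC)CC
F6 | step 25 | cyclodecenone (ten-membered acyloin silyl ether) | CC[Si](CC)(CC)O[C@H]1C/C(C)=C\[C@H](O[Si](C)(C)C)C(=O)[C@@H](O[Si](CC)(CC)CC)[C@H]2[C@@H](C)[C@@H](O[Si](C)(C)C(C)(C)C)C[C@H](O[Si](CC)(CC)CC)[C@]2(C)[C@H]1O[Si](CC)(CC)CC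
F7 | step 25 | ring aldol adduct | CC[Si](CC)(CC)O[C@H]1C/C(C)=C\[C@H](O[Si](C)(C)C)[C@](O)([C@@]3(C)O[C@H](C(C)(C)C)OC3=O)[C@@H](O[Si](CC)(CC)CC)[C@H]2[C@@H](C)[C@@H](O[Si](C)(C)C(C)(C)C)C[C@H](O[Si](CC)(CC)CC)[C@]2(C)[C@H]1O[Si](CC)(CC)CC
F8 | step 25 | silyl-protected briarane lactone | CC[Si](CC)(CC)O[C@H]1C/C(C)=C\[C@@H]2OC(=O)[C@](C)(O)[C@]2(O)[C@@H](O[Si](CC)(CC)CC)[C@H]2[C@@H](C)[C@@H](O[Si](C)(C)C(C)(C)C)C[C@H](O[Si](CC)(CC)CC)[C@]2(C)[C@H]1O[Si](CC)(CC)CC
F9 | step 25 | briarane hexol (C12 silyl ether) | O[C@H]1C/C(C)=C\[C@@H]2OC(=O)[C@](C)(O)[C@]2(O)[C@@H](O)[C@H]2[C@@H](C)[C@@H](O[Si](C)(C)C(C)(C)C)C[C@H](O)[C@]2(C)[C@H]1O
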